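**Retrosynthetic overview**
- Target 20 is a depside. Hydrogenolysis of two benzyl groups and hydrolysis of a dioxolane lead back to the aryl ester 18, which is cut at the ester C–O bond into ring A acid 17 and ring B phenol 9.
- The strategy rests on ring B: C1 carries the carboxyl, C2 and C4 carry oxygen and C6 carries pentyl. This is the imprint of a malonate carbon (C1, with its ester carbonyl as C2) joined to the C3–C6 chain of a pentyl enone.
- A Michael–Claisen annulation of dibenzyl malonate 1 and (E)-non-3-en-2-one 2 forms C1–C6 and C2–C3 and closes ring B as the cyclic 1,3-dione 4. Aromatization gives resorcylate 6, and a temporary 4-O-allyl group lets the 2-hydroxyl be methylated.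
- Ring A is bought as an arene (orsellinic acid 10). Its C6 methyl is extended to the 2-oxopentyl chain by lateral lithiation and Weinreb acylation, and the ketone is carried as a dioxolane so that acid activation cannot close an isocoumarin.
- Ring order: ring B is the only carbocycle built (step 1, aromatized in step 2); rings A and B are joined in step 11.

Key step: step 1

Assumption: ring A is the acyl ring with the 2-oxopentyl chain and ring B is the pentyl-bearing benzoic acid ring. The target is achiral, so the two transient stereocentres of 4 need no absolute control and are drawn as one enantiomer of the racemate.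

**Route**

Step 1
Reactants: 1 dibenzyl malonate; 2 (E)-non-3-en-2-one
Product: 4 benzyl trans-2-hydroxy-4-oxo-6-pentylcyclohex-2-ene-1-carboxylate (racemic), via Michael adduct 3 (not isolated)
Conditions: NaH (1.15 equiv), BnOH (0.1 equiv), THF, 0 °C; add 2, then 65 °C; aq. HCl work-up
Reagents that add atoms: none
Why: The sodium enolate of 1 adds in a Michael reaction to C4 of enone 2 (future C1–C6 bond); proton transfer, relayed by benzyl alcohol and benzyloxide, then exposes the methyl ketone enolate, which attacks one benzyl ester in an intramolecular Claisen (Dieckmann-type) condensation to form C2–C3 and expel benzyloxide. The closest known reaction is the classical malonate plus alkyl vinyl ketone Michael–Claisen route to 6-alkylcyclohexane-1,3-dione carboxylates, run here with the benzyl ester in an aprotic medium where any ester exchange is degenerate. The ring closes by a 6-exo-trig acyl substitution. The C6 centre forms without control in the conjugate addition (racemic), and the C1 centre, flanked by the ester and the enolised dione, should equilibrate to the trans diequatorial arrangement; both are erased in step 2. The step needs 1,4- over 1,2-addition and closure through the methyl rather than the methylene alpha carbon: the soft stabilised malonate anion secures the first, and ring size secures the second, since the methylene enolate could only give a four-membered ring. Deprotonation of the product by the released benzyloxide gives a stable vinylogous carboxylate that pulls the sequence to completion.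

Step 2
Reactants: 4 benzyl trans-2-hydroxy-4-oxo-6-pentylcyclohex-2-ene-1-carboxylate
Product: 6 benzyl 2,4-dihydroxy-6-pentylbenzoate, via bromo dione 5 (not isolated)
Conditions: Br2 (1.0 equiv), DMF, 0 °C → rt, then 80 °C
Reagents that add atoms: none
Why: Electrophilic bromination at C3 of the enolised 1,3-dione followed by 1,4-loss of HBr from the bis-enol (halogenation–dehydrohalogenation aromatization of a cyclohexane-1,3-dione) should give the resorcylate with the benzyl ester in place and erase both stereocentres; one equivalent of Br2 limits bromination of the product ring.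

Step 3
Reactants: 6 benzyl 2,4-dihydroxy-6-pentylbenzoate
Product: 7 benzyl 4-(allyloxy)-2-hydroxy-6-pentylbenzoate
Conditions: allyl bromide (1.05 equiv), K2CO3, acetone, 40 °C
Reagents that add atoms: allyl bromide, C=CCBr
Why: Williamson etherification should occur only at the 4-hydroxyl, because the 2-hydroxyl is held in a hydrogen bond to the ester carbonyl and is much less acidic and nucleophilic under weak carbonate base.

Step 4
Reactants: 7 benzyl 4-(allyloxy)-2-hydroxy-6-pentylbenzoate
Product: 8 benzyl 4-(allyloxy)-2-methoxy-6-pentylbenzoate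
Conditions: MeI, K2CO3, DMF, 50 °C
Reagents that add atoms: iodomethane, CI
Why: Williamson methylation of the hydrogen-bonded 2-hydroxyl needs the more forcing polar aprotic conditions, which the allyl ether and the benzyl ester tolerate.

Step 5
Reactants: 8 benzyl 4-(allyloxy)-2-methoxy-6-pentylbenzoate
Product: 9 benzyl 4-hydroxy-2-methoxy-6-pentylbenzoate
Conditions: Pd(PPh3)4 (5 mol %), morpholine, THF, rt
Reagents that add atoms: none
Why: Tsuji–Trost deallylation: zerovalent palladium ionises the aryl allyl ether to a pi-allyl complex that morpholine captures, while the benzyl ester and the methyl ether are inert.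

Step 6
Reactants: 10 orsellinic acid
Product: 11 methyl 2-hydroxy-4-methoxy-6-methylbenzoate
Conditions: MeI (2.2 equiv), K2CO3, acetone, reflux
Reagents that add atoms: iodomethane, CI
Why: Carboxylate alkylation and Williamson methylation of the free 4-hydroxyl proceed readily, while the hydrogen-bonded 2-hydroxyl should remain free under stoichiometric control in acetone.

Step 7
Reactants: 11 methyl 2-hydroxy-4-methoxy-6-methylbenzoate
Product: 12 methyl 2-(benzyloxy)-4-methoxy-6-methylbenzoate
Conditions: BnBr, K2CO3, DMF, 60 °C
Reagents that add atoms: benzyl bromide, BrCc1ccccc1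
Why: Williamson benzylation in warm DMF overcomes the hydrogen bond of the 2-hydroxyl and installs a group that leaves at the end together with the benzyl ester.

Step 8
Reactants: 12 methyl 2-(benzyloxy)-4-methoxy-6-methylbenzoate
Product: 15 methyl 2-(benzyloxy)-4-methoxy-6-(2-oxopentyl)benzoate, via benzylic lithium species 13 (not isolated), via lithium hemiaminal alkoxide 14 (not isolated)
Conditions: LiN(iPr)2 (1.15 equiv), THF, −78 °C; then PrC(O)N(OMe)Me, −78 °C; AcOH quench at −78 °C
Reagents that add atoms: N-methoxy-N-methylbutanamide, CCCC(=O)N(C)OC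
Why: Lateral (benzylic) lithiation of the ortho-toluate gives an ester-conjugated anion that is acylated by the Weinreb amide; the chelated tetrahedral adduct should persist until the cold acidic quench, which prevents over-addition and proton transfer from the more acidic ketone.

Step 9
Reactants: 15 methyl 2-(benzyloxy)-4-methoxy-6-(2-oxopentyl)benzoate
Product: 16 methyl 2-(benzyloxy)-4-methoxy-6-[(2-propyl-1,3-dioxolan-2-yl)methyl]benzoate
Conditions: Me3SiOCH2CH2OSiMe3, Me3SiOTf (5 mol %), CH2Cl2, −78 → −20 °C; pyridine quench
Reagents that add atoms: 1,2-bis(trimethylsilyloxy)ethane, C[Si](C)(C)OCCO[Si](C)(C)C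
Why: Noyori ketalization forms the dioxolane under aprotic low-temperature conditions that should not drive the keto ester to an isocoumarin; the mask is needed so that later activation of the acid cannot be intercepted by the enol.

Step 10
Reactants: 16 methyl 2-(benzyloxy)-4-methoxy-6-[(2-propyl-1,3-dioxolan-2-yl)methyl]benzoate
Product: 17 2-(benzyloxy)-4-methoxy-6-[(2-propyl-1,3-dioxolan-2-yl)methyl]benzoic acid
Conditions: KOH, DMSO–H2O, 90 °C; then 1 M HCl to pH 4, 0 °C
Reagents that add atoms: potassium hydroxide, [K+].[OH-]
Why: Saponification of the di-ortho-substituted methyl ester needs hydroxide in DMSO with heating, conditions to which the dioxolane and the benzyl ether are stable; cold, mild acidification keeps the ketal intact.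

Step 11
Reactants: 17 2-(benzyloxy)-4-methoxy-6-[(2-propyl-1,3-dioxolan-2-yl)methyl]benzoic acid; 9 benzyl 4-hydroxy-2-methoxy-6-pentylbenzoate
Product: 18 benzyl 4-({2-(benzyloxy)-4-methoxy-6-[(2-propyl-1,3-dioxolan-2-yl)methyl]benzoyl}oxy)-2-methoxy-6-pentylbenzoate
Conditions: DCC, DMAP (10 mol %), CH2Cl2, 0 °C → rt
Reagents that add atoms: none
Why: Steglich esterification: the O-acylisourea is relayed through an acylpyridinium to the unhindered, non-hydrogen-bonded 4-hydroxyl of 9, and with the ketone masked the activated acid cannot form an enol lactone.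

Step 12
Reactants: 18 benzyl 4-({2-(benzyloxy)-4-methoxy-6-[(2-propyl-1,3-dioxolan-2-yl)methyl]benzoyl}oxy)-2-methoxy-6-pentylbenzoate
Product: 19 benzyl 4-{[2-(benzyloxy)-4-methoxy-6-(2-oxopentyl)benzoyl]oxy}-2-methoxy-6-pentylbenzoate
Conditions: 1 M HCl–THF (1:4), rt
Reagents that add atoms: water, O
Why: Acid-catalysed acetal hydrolysis of the dioxolane should be much faster at room temperature than cleavage of the hindered aryl ester or the benzyl ester; the reaction is stopped at full conversion to limit enol lactonisation.

Step 13
Reactants: 19 benzyl 4-{[2-(benzyloxy)-4-methoxy-6-(2-oxopentyl)benzoyl]oxy}-2-methoxy-6-pentylbenzoate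
Product: 20 4-{[2-hydroxy-4-methoxy-6-(2-oxopentyl)benzoyl]oxy}-2-methoxy-6-pentylbenzoic acid (CNP0110448.0)
Conditions: H2 (1 atm), 10% Pd/C, EtOAc, rt
Reagents that add atoms: none
Why: Catalytic hydrogenolysis removes the benzyl ester and the benzyl ether under neutral conditions and should leave the aryl ester and the non-conjugated ketone untouched.

**Compound list**

1 | dibenzyl malonate | O=C(CC(=O)OCc1ccccc1)OCc1ccccc1 | starting material
2 | (E)-non-3-en-2-one | CCCCC/C=C/C(C)=O | starting material
3 | dibenzyl 2-(2-oxononan-4-yl)propanedioate (Michael adduct; racemic, one enantiomer drawn; not isolated) | CCCCC[C@H](CC(C)=O)C(C(=O)OCc1ccccc1)C(=O)OCc1ccccc1 | intermediate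
4 | benzyl trans-2-hydroxy-4-oxo-6-pentylcyclohex-2-ene-1-carboxylate (racemic, one enantiomer drawn) | O=C(OCc1ccccc1)[C@@H]1C(O)=CC(=O)C[C@H]1CCCCC | intermediate
5 | benzyl trans-3-bromo-2-hydroxy-4-oxo-6-pentylcyclohex-2-ene-1-carboxylate (bromo dione; racemic, one enantiomer drawn; not isolated) | O=C(OCc1ccccc1)[C@@H]1C(O)=C(Br)C(=O)C[C@H]1CCCCC | intermediate
6 | benzyl 2,4-dihydroxy-6-pentylbenzoate | CCCCCc1cc(O)cc(O)c1C(=O)OCc1ccccc1 | intermediate
7 | benzyl 4-(allyloxy)-2-hydroxy-6-pentylbenzoate | CCCCCc1cc(OCC=C)cc(O)c1C(=O)OCc1ccccc1 | intermediate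
8 | benzyl 4-(allyloxy)-2-methoxy-6-pentylbenzoate | CCCCCc1cc(OCC=C)cc(OC)c1C(=O)OCc1ccccc1 | intermediate
9 | benzyl 4-hydroxy-2-methoxy-6-pentylbenzoate | CCCCCc1cc(O)cc(OC)c1C(=O)OCc1ccccc1 | intermediate
10 | orsellinic acid (2,4-dihydroxy-6-methylbenzoic acid) | Cc1cc(O)cc(O)c1C(=O)O | starting material
11 | methyl 2-hydroxy-4-methoxy-6-methylbenzoate | COC(=O)c1c(C)cc(OC)cc1O | intermediate
12 | methyl 2-(benzyloxy)-4-methoxy-6-methylbenzoate | COC(=O)c1c(C)cc(OC)cc1OCc1ccccc1 | intermediate
13 | methyl 2-(benzyloxy)-6-(lithiomethyl)-4-methoxybenzoate (benzylic lithium species; not isolated) | [Li]Cc1cc(OC)cc(OCc2ccccc2)c1C(=O)OC | intermediate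
14 | lithium hemiaminal alkoxide from 13 and the Weinreb amide (racemic, one enantiomer drawn; not isolated) | CCC[C@@]([O-])(Cc1cc(OC)cc(OCc2ccccc2)c1C(=O)OC)N(C)OC.[Li+] | intermediate
15 | methyl 2-(benzyloxy)-4-methoxy-6-(2-oxopentyl)benzoate | CCCC(=O)Cc1cc(OC)cc(OCc2ccccc2)c1C(=O)OC | intermediate
16 | methyl 2-(benzyloxy)-4-methoxy-6-[(2-propyl-1,3-dioxolan-2-yl)methyl]benzoate | CCCC1(Cc2cc(OC)cc(OCc3ccccc3)c2C(=O)OC)OCCO1 | intermediate
17 | 2-(benzyloxy)-4-methoxy-6-[(2-propyl-1,3-dioxolan-2-yl)methyl]benzoic acid | CCCC1(Cc2cc(OC)cc(OCc3ccccc3)c2C(=O)O)OCCO1 | intermediate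
18 | benzyl 4-({2-(benzyloxy)-4-methoxy-6-[(2-propyl-1,3-dioxolan-2-yl)methyl]benzoyl}oxy)-2-methoxy-6-pentylbenzoate | CCCCCc1cc(OC(=O)c2c(OCc3ccccc3)cc(OC)cc2CC2(CCC)OCCO2)cc(OC)c1C(=O)OCc1ccccc1 | intermediate
19 | benzyl 4-{[2-(benzyloxy)-4-methoxy-6-(2-oxopentyl)benzoyl]oxy}-2-methoxy-6-pentylbenzoate | CCCCCc1cc(OC(=O)c2c(OCc3ccccc3)cc(OC)cc2CC(=O)CCC)cc(OC)c1C(=O)OCc1ccccc1 | intermediate
20 | 4-{[2-hydroxy-4-methoxy-6-(2-oxopentyl)benzoyl]oxy}-2-methoxy-6-pentylbenzoic acid | CCCCCc1cc(OC(=O)c2c(O)cc(OC)cc2CC(=O)CCC)cc(OC)c1C(=O)O | target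

**Step count**
Total steps: 13. Longest linear sequence: 8 steps (steps 1–5 or 6–10, then 11–13).

**Steps most likely to fail**

1. Step 8 (lateral acylation). The tetrahedral adduct may collapse before the quench. The freed ketone is more acidic than 12 and would then protonate the lateral anion, and its enolate can close onto the neighbouring ester, so conversion would stall and the keto ester would be accompanied by enol lactone. Fallback, from 12 back to 15: the lateral anion of 12 is used in twofold amount, the second equivalent serving as base for the product, and is acylated with ethyl butanoate. The mixture is warmed and then stirred with TsOH in toluene so that all acylated material converges on the isocoumarin 8-(benzyloxy)-6-methoxy-3-propyl-1H-isochromen-1-one F1. KOH in aqueous ethanol opens the enol lactone, and cold acidification gives 2-(benzyloxy)-4-methoxy-6-(2-oxopentyl)benzoic acid F2. Its carboxylate is methylated with MeI and KHCO3 in DMF, a base too weak to enolise the ketone, which returns 15.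

2. Step 2 (aromatization). The electron-rich resorcylate may be brominated further on the ring, and the HBr released in hot DMF may cleave the benzyl ester, after which the free acid would decarboxylate. Fallback, from 4 back to 6: 4 is treated with Me3SiOTf and Et3N to give the bis(silyl) dienol ether benzyl 6-pentyl-2,4-bis(trimethylsilyloxy)cyclohexa-1,3-diene-1-carboxylate F3. DDQ then dehydrogenates it by hydride abstraction, with no halogen and no acid, to benzyl 6-pentyl-2,4-bis(trimethylsilyloxy)benzoate F4. Aqueous citric acid in THF hydrolyses the aryl silyl ethers and gives 6.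

3. Step 12 (ketal hydrolysis). Once the ketone is free, its enol can attack the aryl ester under the acidic conditions and expel phenol 9 (isocoumarin formation); prolonged acid can also hydrolyse the depside ester. Fallback, from 15 back to 19: 15 is converted with ethane-1,2-dithiol and Zn(OTf)2 (cat.) in CH2Cl2 into methyl 2-(benzyloxy)-4-methoxy-6-[(2-propyl-1,3-dithiolan-2-yl)methyl]benzoate F5. This is saponified as in step 10 to 2-(benzyloxy)-4-methoxy-6-[(2-propyl-1,3-dithiolan-2-yl)methyl]benzoic acid F6 and coupled with 9 as in step 11 to benzyl 4-({2-(benzyloxy)-4-methoxy-6-[(2-propyl-1,3-dithiolan-2-yl)methyl]benzoyl}oxy)-2-methoxy-6-pentylbenzoate F7. The dithiolane is then removed with Hg(ClO4)2 and CaCO3 in aqueous THF, a fast, buffered, non-acidic release that returns 19 before the hydrogenolysis.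

**Further compounds**
F1 | step 8 | 8-(benzyloxy)-6-methoxy-3-propyl-1H-isochromen-1-one | CCCC1=Cc2cc(OC)cc(OCc3ccccc3)c2C(=O)O1
F2 | step 8 | 2-(benzyloxy)-4-methoxy-6-(2-oxopentyl)benzoic acid | CCCC(=O)Cc1cc(OC)cc(OCc2ccccc2)c1C(=O)O
F3 | step 2 | benzyl 6-pentyl-2,4-bis(trimethylsilyloxy)cyclohexa-1,3-diene-1-carboxylate (racemic, one enantiomer drawn) | CCCCC[C@@H]1CC(O[Si](C)(C)C)=CC(O[Si](C)(C)C)=C1C(=O)OCc1ccccc1
F4 | step 2 | benzyl 6-pentyl-2,4-bis(trimethylsilyloxy)benzoate | CCCCCc1cc(O[Si](C)(C)C)cc(O[Si](C)(C)C)c1C(=O)OCc1ccccc1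
F5 | step 12 | methyl 2-(benzyloxy)-4-methoxy-6-[(2-propyl-1,3-dithiolan-2-yl)methyl]benzoate | CCCC1(Cc2cc(OC)cc(OCc3ccccc3)c2C(=O)OC)SCCS1
F6 | step 12 | 2-(benzyloxy)-4-methoxy-6-[(2-propyl-1,3-dithiolan-2-yl)methyl]benzoic acid | CCCC1(Cc2cc(OC)cc(OCc3ccccc3)c2C(=O)O)SCCS1
F7 | step 12 | benzyl 4-({2-(benzyloxy)-4-methoxy-6-[(2-propyl-1,3-dithiolan-2-yl)methyl]benzoyl}oxy)-2-methoxy-6-pentylbenzoate | CCCCCc1cc(OC(=O)c2c(OCc3ccccc3)cc(OC)cc2CC2(CCC)SCCS2)cc(OC)c1C(=O)OCc1ccccc1
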